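Assumption: commercial crotonaldehyde (≥95% E) is used as the (E)-enal; both side-chain centres of the target read as (S) from the SMILES. This route is a paper design and has not been run.

## Retrosynthetic overview

1. Target ⇐ hydrogenolysis of its bis(O-benzyl) ether; the outer phenols stay masked as benzyl ethers to the end.
2. The two (S)-3-hydroxybutanoate C–O bonds ⇐ central catechol + 2 × (2R,3S)-2,3-epoxybutanal by carbene internal-redox acylation; the epoxide ⇐ (E)-crotonaldehyde + H2O2 by amine-catalysed asymmetric epoxidation, the source of both stereocentres.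
3. That catechol ⇐ oxidative demethylenation of a benzodioxole carrying the acetate/3-phenylpropanoate pair ⇐ stepwise acylation of a 4,7-diaryl-1,3-benzodioxole-5,6-diol; the two ortho pairs of oxygens are told apart as MOM ethers versus methylenedioxy.
4. The two aryl–aryl bonds ⇐ double ortho-metalation/Negishi coupling of 5,6-bis(methoxymethoxy)-1,3-benzodioxole with 4-(benzyloxy)bromobenzene; the tetra-oxygenated core ⇐ sesamol by ortho-oxygenation.
5. Rings: all three benzene rings are bought; the only ring made is the oxirane (formed in step 7, opened in step 8), and the dioxole ring of sesamol is removed in step 6.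

## Route

Step 1
Reactants: 1 sesamol (1,3-benzodioxol-5-ol); 2 IBX (2-iodoxybenzoic acid)
Product: 4 1,3-benzodioxole-5,6-diol, via 1,3-benzodioxole-5,6-dione 3 (not isolated)
Conditions: IBX (1.2 equiv), DMF, rt; then aq. Na2S2O4, EtOAc, rt, Ar
Reagents that add atoms: IBX, O=C1OI(=O)(O)c2ccccc12
Why: IBX-mediated regioselective ortho-oxygenation of an electron-rich phenol (oxygen passes from the aryloxy-iodane to the less hindered ortho carbon, the para position being blocked) gives o-quinone 3, which Na2S2O4 reduces in the same pot to the air-sensitive catechol.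

Step 2
Reactants: 4 1,3-benzodioxole-5,6-diol; 5 chloromethyl methyl ether (MOMCl)
Product: 6 5,6-bis(methoxymethoxy)-1,3-benzodioxole
Conditions: MOMCl (2.5 equiv), i-Pr2NEt, CH2Cl2, 0 °C → rt
Reagents that add atoms: chloromethyl methyl ether, COCCl
Why: Williamson-type O-alkylation of both phenols by the reactive α-chloro ether (MOM protection) masks the first ortho pair of oxygens and installs the directing groups for step 3.

Step 3
Reactants: 6 5,6-bis(methoxymethoxy)-1,3-benzodioxole; 7 1-(benzyloxy)-4-bromobenzene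
Product: 10 4,7-bis[4-(benzyloxy)phenyl]-5,6-bis(methoxymethoxy)-1,3-benzodioxole, via 4,7-dilithio-5,6-bis(methoxymethoxy)-1,3-benzodioxole 8 (not isolated), via 4,7-bis(chlorozincio)-5,6-bis(methoxymethoxy)-1,3-benzodioxole 9 (not isolated)
Conditions: n-BuLi (2.3 equiv), TMEDA, Et2O, 0 °C → rt; ZnCl2, THF; 7 (2.4 equiv), Pd2(dba)3 (2 mol %), XPhos (8 mol %), 60 °C
Reagents that add atoms: 1-(benzyloxy)-4-bromobenzene, Brc1ccc(OCc2ccccc2)cc1
Why: Double directed ortho-metalation takes the only two ring hydrogens (each flanked by OMOM and a dioxole oxygen), Li-to-Zn exchange gives 9, and zerovalent palladium with XPhos joins it twice to 7 in a Negishi coupling, so the benzyl ethers never meet butyllithium.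

Step 4
Reactants: 10 4,7-bis[4-(benzyloxy)phenyl]-5,6-bis(methoxymethoxy)-1,3-benzodioxole
Product: 11 4,7-bis[4-(benzyloxy)phenyl]-1,3-benzodioxole-5,6-diol
Conditions: 3 M HCl, MeOH/THF (degassed), 45 °C, Ar; used directly
Reagents that add atoms: none
Why: Acid-catalysed acetal solvolysis removes both MOM groups while the methylenedioxy ring and the aryl benzyl ethers stay, so the two ortho pairs of oxygens are now differentiated.

Step 5
Reactants: 11 4,7-bis[4-(benzyloxy)phenyl]-1,3-benzodioxole-5,6-diol; 12 3-phenylpropanoyl chloride; 13 acetic anhydride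
Product: 15 6-acetoxy-4,7-bis[4-(benzyloxy)phenyl]-1,3-benzodioxol-5-yl 3-phenylpropanoate, via 4,7-bis[4-(benzyloxy)phenyl]-6-hydroxy-1,3-benzodioxol-5-yl 3-phenylpropanoate 14 (not isolated)
Conditions: 12 (1.0 equiv, slow addition), i-Pr2NEt, CH2Cl2, −78 → −20 °C; then Ac2O (3 equiv), DMAP (10 mol %), → rt
Reagents that add atoms: 3-phenylpropanoyl chloride, O=C(Cl)CCc1ccccc1; acetic anhydride, CC(=O)OC(C)=O
Why: Kinetic mono-acylation of the catechol monoanion (the second hydroxyl is hindered and hydrogen-bonded to the new ester) followed by exhaustive DMAP-catalysed acetylation in the same pot (nucleophilic acyl substitution) gives the mixed diester, and any acyl shift between the two neighbouring oxygens is degenerate because 11 is symmetric.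

Step 6
Reactants: 15 6-acetoxy-4,7-bis[4-(benzyloxy)phenyl]-1,3-benzodioxol-5-yl 3-phenylpropanoate
Product: 17 2-acetoxy-3,6-bis[4-(benzyloxy)phenyl]-4,5-dihydroxyphenyl 3-phenylpropanoate, via 2,6-diacetoxy-4,7-bis[4-(benzyloxy)phenyl]-1,3-benzodioxol-5-yl 3-phenylpropanoate 16 (not isolated)
Conditions: Pb(OAc)4 (1.5 equiv), benzene, 80 °C; then AcOH/H2O/THF, rt
Reagents that add atoms: none
Why: Oxidative demethylenation, in which tetravalent lead acetoxylates the doubly oxygen-activated O–CH2–O carbon to the orthoformate-type acetate 16 and mild aqueous acid hydrolyses this to the catechol without touching aryl esters or benzyl ethers, while acyl migration to the new hydroxyls is blocked because an aryl-bearing carbon separates the two oxygen pairs.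

Step 7
Reactants: 18 (E)-but-2-enal (crotonaldehyde); 19 hydrogen peroxide
Product: 20 (2R,3S)-3-methyloxirane-2-carbaldehyde
Conditions: (R)-2-{bis[3,5-bis(trifluoromethyl)phenyl](trimethylsilyloxy)methyl}pyrrolidine (10 mol %), 35% aq. H2O2 (1.3 equiv), CH2Cl2, rt; MnO2, MgSO4, SiO2 plug; used as a titrated CH2Cl2 solution
Reagents that add atoms: hydrogen peroxide, OO
Why: Iminium–enamine organocatalysis (Jørgensen-type epoxidation) in which the silyloxydiarylmethyl arm of the (R)-catalyst blocks the Re face of C3 of the E-iminium ion, hydroperoxide adds to the Si face (sets 3S) and the enamine closes the ring to the trans-(2R,3S) epoxide; the catalyst enantiomer is assigned from the steric-shielding model, with the sense to be confirmed on an aliquot converted to the known methyl 3-hydroxybutanoate.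

Step 8
Reactants: 17 2-acetoxy-3,6-bis[4-(benzyloxy)phenyl]-4,5-dihydroxyphenyl 3-phenylpropanoate; 20 (2R,3S)-3-methyloxirane-2-carbaldehyde
Product: 21 2-acetoxy-3,6-bis[4-(benzyloxy)phenyl]-4,5-bis{[(3S)-3-hydroxybutanoyl]oxy}phenyl 3-phenylpropanoate
Conditions: 20 (3 equiv, syringe pump), 2-mesityl-6,7-dihydro-5H-pyrrolo[2,1-c][1,2,4]triazol-2-ium chloride (10 mol %), i-Pr2NEt (30 mol %), 4 Å MS, CH2Cl2, 30 °C, Ar
Reagents that add atoms: (2R,3S)-3-methyloxirane-2-carbaldehyde, C[C@@H]1O[C@H]1C=O
Why: Proposed new method: carbene-catalysed internal-redox double O-acylation of a hindered catechol, in which the triazolylidene adds to the aldehyde of 20, the Breslow intermediate opens the epoxide by C2–O cleavage (the C3–O bond is untouched, so 3S is kept), tautomerisation gives the (S)-3-hydroxybutanoyl azolium, and the hydrogen-bonded catecholate of 17 takes the acyl group on each oxygen with release of the carbene; the closest known reaction type is the NHC redox esterification of α,β-epoxy aldehydes with simple aliphatic alcohols to β-hydroxy esters, which to my knowledge has not been shown for a di-ortho-substituted catechol as a two-fold acyl acceptor giving unprotected β-hydroxy aryl esters.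

Step 9
Reactants: 21 2-acetoxy-3,6-bis[4-(benzyloxy)phenyl]-4,5-bis{[(3S)-3-hydroxybutanoyl]oxy}phenyl 3-phenylpropanoate
Product: 22 2-acetoxy-4,5-bis{[(3S)-3-hydroxybutanoyl]oxy}-3,6-bis(4-hydroxyphenyl)phenyl 3-phenylpropanoate (CNP0304225.2)
Conditions: H2 (1 atm), 10% Pd/C, EtOAc/THF, rt
Reagents that add atoms: none
Why: Hydrogenolysis of the two aryl benzyl ethers over Pd/C in a non-nucleophilic solvent leaves the four aryl esters, the free secondary alcohols and both stereocentres untouched.

## Compound list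

1 | sesamol (1,3-benzodioxol-5-ol) | Oc1ccc2OCOc2c1 | starting material
2 | IBX (2-iodoxybenzoic acid) | O=C1OI(=O)(O)c2ccccc12 | starting material
3 | 1,3-benzodioxole-5,6-dione | O=C1C=C2OCOC2=CC1=O | intermediate
4 | 1,3-benzodioxole-5,6-diol | Oc1cc2OCOc2cc1O | intermediate
5 | chloromethyl methyl ether | COCCl | starting material
6 | 5,6-bis(methoxymethoxy)-1,3-benzodioxole | COCOc1cc2OCOc2cc1OCOC | intermediate
7 | 1-(benzyloxy)-4-bromobenzene | Brc1ccc(OCc2ccccc2)cc1 | starting material
8 | 4,7-dilithio-5,6-bis(methoxymethoxy)-1,3-benzodioxole | [Li]c1c(OCOC)c(OCOC)c([Li])c2OCOc12 | intermediate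
9 | 4,7-bis(chlorozincio)-5,6-bis(methoxymethoxy)-1,3-benzodioxole | Cl[Zn]c1c(OCOC)c(OCOC)c([Zn]Cl)c2OCOc12 | intermediate
10 | 4,7-bis[4-(benzyloxy)phenyl]-5,6-bis(methoxymethoxy)-1,3-benzodioxole | COCOc1c(OCOC)c(-c2ccc(OCc3ccccc3)cc2)c2OCOc2c1-c1ccc(OCc2ccccc2)cc1 | intermediate
11 | 4,7-bis[4-(benzyloxy)phenyl]-1,3-benzodioxole-5,6-diol | Oc1c(O)c(-c2ccc(OCc3ccccc3)cc2)c2OCOc2c1-c1ccc(OCc2ccccc2)cc1 | intermediate
12 | 3-phenylpropanoyl chloride | O=C(Cl)CCc1ccccc1 | starting material
13 | acetic anhydride | CC(=O)OC(C)=O | starting material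
14 | 4,7-bis[4-(benzyloxy)phenyl]-6-hydroxy-1,3-benzodioxol-5-yl 3-phenylpropanoate | O=C(CCc1ccccc1)Oc1c(O)c(-c2ccc(OCc3ccccc3)cc2)c2OCOc2c1-c1ccc(OCc2ccccc2)cc1 | intermediate
15 | 6-acetoxy-4,7-bis[4-(benzyloxy)phenyl]-1,3-benzodioxol-5-yl 3-phenylpropanoate | CC(=O)Oc1c(OC(=O)CCc2ccccc2)c(-c2ccc(OCc3ccccc3)cc2)c2OCOc2c1-c1ccc(OCc2ccccc2)cc1 | intermediate
16 | 2,6-diacetoxy-4,7-bis[4-(benzyloxy)phenyl]-1,3-benzodioxol-5-yl 3-phenylpropanoate (acetal carbon racemic) | CC(=O)OC1Oc2c(-c3ccc(OCc4ccccc4)cc3)c(OC(C)=O)c(OC(=O)CCc3ccccc3)c(-c3ccc(OCc4ccccc4)cc3)c2O1 | intermediate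
17 | 2-acetoxy-3,6-bis[4-(benzyloxy)phenyl]-4,5-dihydroxyphenyl 3-phenylpropanoate | CC(=O)Oc1c(OC(=O)CCc2ccccc2)c(-c2ccc(OCc3ccccc3)cc2)c(O)c(O)c1-c1ccc(OCc2ccccc2)cc1 | intermediate
18 | (E)-but-2-enal (crotonaldehyde) | C/C=C/C=O | starting material
19 | hydrogen peroxide | OO | starting material
20 | (2R,3S)-3-methyloxirane-2-carbaldehyde (trans) | C[C@@H]1O[C@H]1C=O | intermediate
21 | 2-acetoxy-3,6-bis[4-(benzyloxy)phenyl]-4,5-bis{[(3S)-3-hydroxybutanoyl]oxy}phenyl 3-phenylpropanoate | CC(=O)Oc1c(OC(=O)CCc2ccccc2)c(-c2ccc(OCc3ccccc3)cc2)c(OC(=O)C[C@H](C)O)c(OC(=O)C[C@H](C)O)c1-c1ccc(OCc2ccccc2)cc1 | intermediate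
22 | 2-acetoxy-4,5-bis{[(3S)-3-hydroxybutanoyl]oxy}-3,6-bis(4-hydroxyphenyl)phenyl 3-phenylpropanoate | CC(=O)Oc1c(OC(=O)CCc2ccccc2)c(-c2ccc(O)cc2)c(OC(=O)C[C@H](C)O)c(OC(=O)C[C@H](C)O)c1-c1ccc(O)cc1 | target

## Step count and risk

Total steps: 9. Longest linear sequence: 8 (steps 1–6, 8, 9); step 7 is a one-step branch that joins at step 8.

The three steps most likely to fail:

**Step 8 (the proposed new step).** The risks are acylation of the freed β-hydroxyl by a further acyl azolium (oligo-ester), loss of water from the acyl azolium to a crotonate, and slow attack by the hindered second phenol. Because each side chain is set independently from 20, the (R,R)-enantiomer is statistically negligible; the minor (R,S)/(S,R) diastereomers must be removed at 21, which may be difficult because the stereocentres are remote. The fallback uses only known chemistry; it sets out from 20 (with 17) and comes back to the route at 22. Open 20 with methanol under the same carbene catalyst (the established alcohol version of the redox esterification) to give methyl (S)-3-hydroxybutanoate F4. Benzylate under acid (benzyl 2,2,2-trichloroacetimidate, cat. TfOH, CH2Cl2) to methyl (S)-3-(benzyloxy)butanoate F5. Saponify (LiOH, THF/H2O, 0 °C) to (S)-3-(benzyloxy)butanoic acid F6. Couple this twice to 17 (EDC·HCl, DMAP, CH2Cl2; Steglich-type esterification) to give 2-acetoxy-3,6-bis[4-(benzyloxy)phenyl]-4,5-bis{[(3S)-3-(benzyloxy)butanoyl]oxy}phenyl 3-phenylpropanoate F7. The hydrogenolysis conditions of step 9 then remove all four benzyl groups at once and deliver 22.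

**Step 3 (double metalation/Negishi).** The second lithiation may be incomplete and the coupling may stall at the mono-aryl stage. The fallback sets out from 6 and comes back at 10. Brominate both ring positions electrophilically (NBS, MeCN, 0 °C) to 4,7-dibromo-5,6-bis(methoxymethoxy)-1,3-benzodioxole F1. Then couple twice with commercial 4-(benzyloxy)phenylboronic acid (Pd(OAc)2, SPhos, K3PO4, toluene/H2O, 90 °C; Suzuki–Miyaura) to reach 10.

**Step 5 (one-pot mixed acylation).** Mono-acylation may be unselective, giving the two symmetric diesters beside 15. The fallback sets out from 11 and comes back at 15. Condense 11 with triethyl orthoacetate (cat. PPTS, toluene, 80 °C) to the cyclic orthoester 4,8-bis[4-(benzyloxy)phenyl]-2-ethoxy-2-methylbenzo[1,2-d:4,5-d']bis[1,3]dioxole F2. Mild hydrolysis (AcOH/H2O/THF, rt) can open it only to the mono-acetate 4,7-bis[4-(benzyloxy)phenyl]-6-hydroxy-1,3-benzodioxol-5-yl acetate F3. Acylate the remaining hydroxyl with 12 (pyridine, DMAP, CH2Cl2) to reach 15.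

## Further compounds

F1 | step 3 | 4,7-dibromo-5,6-bis(methoxymethoxy)-1,3-benzodioxole | COCOc1c(OCOC)c(Br)c2OCOc2c1Br
F2 | step 5 | 4,8-bis[4-(benzyloxy)phenyl]-2-ethoxy-2-methylbenzo[1,2-d:4,5-d']bis[1,3]dioxole | CCOC1(C)Oc2c(O1)c(-c3ccc(OCc4ccccc4)cc3)c3OCOc3c2-c2ccc(OCc3ccccc3)cc2
F3 | step 5 | 4,7-bis[4-(benzyloxy)phenyl]-6-hydroxy-1,3-benzodioxol-5-yl acetate | CC(=O)Oc1c(O)c(-c2ccc(OCc3ccccc3)cc2)c2OCOc2c1-c1ccc(OCc2ccccc2)cc1
F4 | step 8 | methyl (S)-3-hydroxybutanoate | COC(=O)C[C@H](C)O
F5 | step 8 | methyl (S)-3-(benzyloxy)butanoate | COC(=O)C[C@H](C)OCc1ccccc1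
F6 | step 8 | (S)-3-(benzyloxy)butanoic acid | OC(=O)C[C@H](C)OCc1ccccc1
F7 | step 8 | 2-acetoxy-3,6-bis[4-(benzyloxy)phenyl]-4,5-bis{[(3S)-3-(benzyloxy)butanoyl]oxy}phenyl 3-phenylpropanoate | CC(=O)Oc1c(OC(=O)CCc2ccccc2)c(-c2ccc(OCc3ccccc3)cc2)c(OC(=O)C[C@H](C)OCc2ccccc2)c(OC(=O)C[C@H](C)OCc2ccccc2)c1-c1ccc(OCc2ccccc2)cc1
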